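**Strategy**

The target is cut at C11=C12 (Wittig) and at the C8–C9 acyl–vinyl bond (Stille acylation); everything rests on how ring A, the 3-hydroxy-2,6,6-trimethylcyclohexene carrying C7, is made. Its C5 and the attached methyl are inserted as one CH(CH3) unit from diazoethane into the C(=O)–CH2 bond of (S)-4-silyloxy-2,2-dimethylcyclopentanone, a one-carbon ring expansion. The step exploits that C5 lies between C4H2 and C6 while the gem-dimethyl C1 flanks C6: C1 directs the migration, blocks a second insertion and leaves a ketone with one enolisable site, so the C5=C6 alkene can only form in the ring. C3 is set beforehand by asymmetric conjugate borylation.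

Key step: step 4

Remark: carotenoid numbering is used for positions of the target (C1–C20 for the half with ring A, primed numbers for the half with ring B, the 3-hydroxycyclohex-2-ene end); ketone 7 is carried as a mixture of epimers at its methyl-bearing carbon, which becomes sp2 in step 5; compounds 20 and 21 are racemic and one enantiomer is drawn.

**Route**

Step 1
Reactants: 1 2,2-dimethylcyclopentan-1-one
Product: 2 5,5-dimethylcyclopent-2-en-1-one
Conditions: 2-iodoxybenzoic acid (IBX), DMSO, 70 °C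
Reagents that add atoms: none
Why: IBX-mediated α,β-dehydrogenation of a ketone; only one α-CH2 is enolisable, so a single enone should form.

Step 2
Reactants: 2 5,5-dimethylcyclopent-2-en-1-one
Product: 4 (S)-4-hydroxy-2,2-dimethylcyclopentan-1-one, via β-boryl ketone 3 (not isolated)
Conditions: B2pin2, CuCl (5 mol %), NaOtBu (5 mol %), (R)-1-[(S)-2-(diphenylphosphino)ferrocenyl]ethyldicyclohexylphosphine (Josiphos-type ligand, 6 mol %; its mirror image is taken if a test run shows the opposite sense), MeOH, THF, 23 °C; then NaBO3·4H2O, THF/H2O, 23 °C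
Reagents that add atoms: bis(pinacolato)diboron, CC1(C)OB(OC1(C)C)B1OC(C)(C)C(C)(C)O1 (boron of 3); sodium perborate, [Na+].[Na+].O[B-]1(O)OO[B-](O)(O)OO1 (hydroxyl oxygen of 4)
Why: Copper-catalysed enantioselective conjugate borylation followed by stereoretentive C–B oxidation; the chiral copper–boryl complex selects the enone face and so sets the carbinol centre that becomes C3 of the target.

Step 3
Reactants: 4 (S)-4-hydroxy-2,2-dimethylcyclopentan-1-one
Product: 5 (S)-4-[(tert-butyldimethylsilyl)oxy]-2,2-dimethylcyclopentan-1-one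
Conditions: TBSCl, imidazole, DMF, 0 → 23 °C
Reagents that add atoms: tert-butyldimethylsilyl chloride, CC(C)(C)[Si](C)(C)Cl
Why: Standard silyl ether formation; the weak base imidazole should not trigger β-elimination of the β-oxygenated ketone.

Step 4
Reactants: 5 (S)-4-[(tert-butyldimethylsilyl)oxy]-2,2-dimethylcyclopentan-1-one
Product: 7 (4R)-4-[(tert-butyldimethylsilyl)oxy]-2,2,6-trimethylcyclohexan-1-one (C6 epimers), via diazonium alkoxide 6 (not isolated)
Conditions: diazoethane (pre-formed ethereal solution, excess), Sc(OTf)3 (10 mol %), CH2Cl2, −78 → −40 °C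
Reagents that add atoms: diazoethane, CC=[N+]=[N-]
Why: Sc(OTf)3 activates the carbonyl of 5, the nucleophilic carbon of diazoethane adds to give the β-oxido diazonium 6, and a 1,2-shift of the ring CH2 with loss of N2 delivers the homologated ketone, so that the new CH(CH3) unit (C5 and its methyl in the target) sits between the carbonyl carbon (C6) and C4. The closest known reaction type is the Lewis-acid-promoted diazoalkane homologation of cycloalkanones (Büchner–Curtius–Schlotterbeck reaction, Tiffeneau–Demjanov manifold), as in the D-homoannulation of 17-oxo steroids, whose carbonyl is likewise flanked by a quaternary carbon. No ring is closed by cyclisation: the six-membered ring A arises from the five-membered ring by migration of a ring C–C bond, so no exo or endo mode applies. The only new stereocentre, the methyl-bearing C6 of 7, forms without control and is irrelevant because it becomes sp2 in step 5, while the silyloxy-bearing centre is untouched (S in 5 and R in 7 only through a change in CIP priorities). The step needs migration of CH2 in preference to the quaternary carbon and a single insertion; the gem-dimethyl group should secure both, since the less substituted α-carbon migrates in this manifold and the α,α,α'-trisubstituted product is too hindered to react again.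

Step 5
Reactants: 7 (4R)-4-[(tert-butyldimethylsilyl)oxy]-2,2,6-trimethylcyclohexan-1-one
Product: 8 (R)-4-[(tert-butyldimethylsilyl)oxy]-2,6,6-trimethylcyclohex-1-en-1-yl trifluoromethanesulfonate
Conditions: KN(SiMe3)2, THF, −78 °C; PhNTf2, −78 → 0 °C
Reagents that add atoms: N-phenylbis(trifluoromethanesulfonimide), O=S(=O)(N(c1ccccc1)S(=O)(=O)C(F)(F)F)C(F)(F)F
Why: Enolate O-triflation; the ketone has a single α-hydrogen, so only the tetrasubstituted C5=C6 enol triflate can form and the epimeric centre is erased.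

Step 6
Reactants: 8 (R)-4-[(tert-butyldimethylsilyl)oxy]-2,6,6-trimethylcyclohex-1-en-1-yl trifluoromethanesulfonate
Product: 9 ethyl 2-[(R)-4-[(tert-butyldimethylsilyl)oxy]-2,6,6-trimethylcyclohex-1-en-1-yl]acetate
Conditions: BrZnCH2CO2Et (preformed THF solution), Pd(dba)2 (5 mol %), 1,2,3,4,5-pentaphenyl-1'-(di-tert-butylphosphino)ferrocene (5 mol %), LiCl, THF, 50 °C
Reagents that add atoms: (2-ethoxy-2-oxoethyl)zinc bromide, CCOC(=O)C[Zn]Br
Why: Negishi-type coupling of a Reformatsky reagent with an alkenyl triflate under zerovalent palladium catalysis, which attaches C7–C8 and keeps the alkene fixed in the ring as the β,γ-unsaturated ester.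

Step 7
Reactants: 9 ethyl 2-[(R)-4-[(tert-butyldimethylsilyl)oxy]-2,6,6-trimethylcyclohex-1-en-1-yl]acetate
Product: 10 2-[(R)-4-[(tert-butyldimethylsilyl)oxy]-2,6,6-trimethylcyclohex-1-en-1-yl]acetic acid
Conditions: LiOH·H2O, THF/MeOH/H2O, 23 °C; then cold 0.5 M HCl to pH 4
Reagents that add atoms: lithium hydroxide, [Li+].[OH-]
Why: Ester saponification; the tetrasubstituted ring alkene should not move into conjugation and the secondary silyl ether survives brief cold dilute acid.

Step 8
Reactants: 11 but-2-yne-1,4-diol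
Product: 12 (E)-2-(tributylstannyl)but-2-ene-1,4-diol
Conditions: Bu3SnH, PdCl2(PPh3)2 (2 mol %), THF, 23 °C
Reagents that add atoms: tributyltin hydride, CCCC[SnH](CCCC)CCCC
Why: Palladium-catalysed syn-hydrostannation of a symmetrical alkyne, which poses no regiochemical question and places the two CH2OH groups cis (the later C19 and C11).

Step 9
Reactants: 12 (E)-2-(tributylstannyl)but-2-ene-1,4-diol
Product: 13 (E)-4-[(tert-butyldimethylsilyl)oxy]-2-(tributylstannyl)but-2-en-1-ol
Conditions: TBSCl (1.0 equiv), imidazole, CH2Cl2, −30 °C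
Reagents that add atoms: tert-butyldimethylsilyl chloride, CC(C)(C)[Si](C)(C)Cl
Why: Sterically controlled monosilylation; the hydroxyl next to the Bu3Sn-bearing carbon is shielded, so the distal CH2OH should react first at low temperature.

Step 10
Reactants: 13 (E)-4-[(tert-butyldimethylsilyl)oxy]-2-(tributylstannyl)but-2-en-1-ol; 14 (E)-dec-2-enoic acid
Product: 15 (E)-4-[(tert-butyldimethylsilyl)oxy]-2-(tributylstannyl)but-2-en-1-yl (E)-dec-2-enoate
Conditions: DCC, DMAP (cat.), CH2Cl2, 0 → 23 °C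
Reagents that add atoms: none
Why: Steglich esterification of the remaining primary alcohol, which installs the C19 ester of the target at the outset.

Step 11
Reactants: 10 2-[(R)-4-[(tert-butyldimethylsilyl)oxy]-2,6,6-trimethylcyclohex-1-en-1-yl]acetic acid; 15 (E)-4-[(tert-butyldimethylsilyl)oxy]-2-(tributylstannyl)but-2-en-1-yl (E)-dec-2-enoate
Product: 17 (2E)-4-[(tert-butyldimethylsilyl)oxy]-2-{2-[(4R)-4-[(tert-butyldimethylsilyl)oxy]-2,6,6-trimethylcyclohex-1-en-1-yl]acetyl}but-2-en-1-yl (2E)-dec-2-enoate, via acid chloride 16 (not isolated)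
Conditions: 1-chloro-N,N,2-trimethylprop-1-en-1-amine, CH2Cl2, 0 → 23 °C, evaporate; then 15, Pd2(dba)3 (2.5 mol %), tri(2-furyl)phosphine (10 mol %), CuI (10 mol %), THF, 45 °C
Reagents that add atoms: 1-chloro-N,N,2-trimethylprop-1-en-1-amine, CC(C)=C(Cl)N(C)C (supplies the chlorine of 16; no atom of it remains in 17)
Why: Neutral acid chloride formation followed by the Stille ketone synthesis (acyl chloride–alkenylstannane coupling), which forms C8–C9 with retention of alkene geometry and so places C19 cis to C11.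

Step 12
Reactants: 17 the bis-silyl ether from step 11
Product: 18 (2E)-4-hydroxy-2-{2-[(4R)-4-hydroxy-2,6,6-trimethylcyclohex-1-en-1-yl]acetyl}but-2-en-1-yl (2E)-dec-2-enoate
Conditions: HF·pyridine, pyridine, THF, 0 → 23 °C
Reagents that add atoms: none
Why: Buffered fluoride cleavage of both silyl ethers, which should leave the allylic ester and the β,γ-unsaturated ketone untouched.

Step 13
Reactants: 18 the diol from step 12
Product: 19 (2E)-2-{2-[(4R)-4-hydroxy-2,6,6-trimethylcyclohex-1-en-1-yl]acetyl}-4-oxobut-2-en-1-yl (2E)-dec-2-enoate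
Conditions: activated MnO2 (excess), CH2Cl2, 23 °C
Reagents that add atoms: none
Why: MnO2 oxidises only the primary allylic alcohol (C11) to the aldehyde; the saturated secondary hydroxyl at C3 is inert to it.

Step 14
Reactants: 20 racemic α-ionone, (E)-4-(2,6,6-trimethylcyclohex-2-en-1-yl)but-3-en-2-one
Product: 21 racemic trans-3-hydroxy-α-ionone, (E)-4-[(1R*,4R*)-4-hydroxy-2,6,6-trimethylcyclohex-2-en-1-yl]but-3-en-2-one
Conditions: engineered cytochrome P450 BM3 monooxygenase (CYP102A1 variant), NADP+ (cat.), glucose, glucose dehydrogenase, air, phosphate buffer pH 7.5, 2% DMSO, 30 °C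
Reagents that add atoms: dioxygen, O=O
Why: Enzymatic allylic C–H hydroxylation by a cytochrome P450 monooxygenase, which should oxidise C3 only and anti to the C6 side chain, giving the trans relative configuration that no small oxidant delivers directly.

Step 15
Reactants: 21 racemic trans-3-hydroxy-α-ionone
Product: 22 (E)-4-[(1R,4R)-4-hydroxy-2,6,6-trimethylcyclohex-2-en-1-yl]but-3-en-2-one
Conditions: Pseudomonas fluorescens lipase, vinyl acetate, tert-butyl methyl ether, 30 °C, stopped near half conversion; chromatography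
Reagents that add atoms: none
Why: Lipase-catalysed kinetic resolution by enantioselective acyl transfer; by the empirical size rule for lipases, with the gem-dimethyl flank as the large group, the (3S,6S)-alcohol should be acetylated and the (3R,6R)-alcohol recovered, which fixes both stereocentres of ring B.

Step 16
Reactants: 22 (E)-4-[(1R,4R)-4-hydroxy-2,6,6-trimethylcyclohex-2-en-1-yl]but-3-en-2-one
Product: 23 (1E)-1-[(1R,4R)-4-hydroxy-2,6,6-trimethylcyclohex-2-en-1-yl]-3-methylpenta-1,4-dien-3-ol (both carbinol epimers)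
Conditions: vinylMgBr (3 equiv), THF, −40 → 0 °C
Reagents that add atoms: vinylmagnesium bromide, C=C[Mg]Br
Why: Grignard 1,2-addition to the methyl ketone of the enone; the new tertiary centre is lost in step 17, so its configuration does not matter.

Step 17
Reactants: 23 the vinyl carbinol from step 16
Product: 24 [(2E,4E)-5-[(1R,4R)-4-hydroxy-2,6,6-trimethylcyclohex-2-en-1-yl]-3-methylpenta-2,4-dien-1-yl]triphenylphosphonium bromide
Conditions: PPh3·HBr, MeOH, 0 → 23 °C; crystallisation
Reagents that add atoms: triphenylphosphine hydrobromide, [Br-].[PH+](c1ccccc1)(c1ccccc1)c1ccccc1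
Why: Acid-mediated allylic transposition with phosphonium salt formation; the tertiary, doubly allylic alcohol ionises and PPh3 attacks the terminal carbon, while the less easily ionised ring allylic alcohol should survive.

Step 18
Reactants: 24 the C15 phosphonium bromide; 25 (2E,4E,6E)-2,7-dimethylocta-2,4,6-trienedial
Product: 26 (2E,4E,6E,8E,10E,12E)-13-[(1R,4R)-4-hydroxy-2,6,6-trimethylcyclohex-2-en-1-yl]-2,7,11-trimethyltrideca-2,4,6,8,10,12-hexaenal
Conditions: 25 (2.5 equiv), NaOMe, MeOH/CH2Cl2, 0 → 23 °C; then warm in heptane (Z to E equilibration)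
Reagents that add atoms: none
Why: Wittig olefination with excess dialdehyde to favour reaction at one aldehyde only; the new disubstituted C11'=C12' bond should equilibrate thermally to E.

Step 19
Reactants: 26 the C25 aldehyde
Product: 27 (2E,4E,6E,8E,10E,12E)-13-[(1R,4R)-4-hydroxy-2,6,6-trimethylcyclohex-2-en-1-yl]-2,7,11-trimethyltrideca-2,4,6,8,10,12-hexaen-1-ol
Conditions: NaBH4, MeOH/THF, 0 °C
Reagents that add atoms: none
Why: 1,2-Reduction of the conjugated aldehyde by borohydride.

Step 20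
Reactants: 27 the C25 diol
Product: 28 [(2E,4E,6E,8E,10E,12E)-13-[(1R,4R)-4-hydroxy-2,6,6-trimethylcyclohex-2-en-1-yl]-2,7,11-trimethyltrideca-2,4,6,8,10,12-hexaen-1-yl]triphenylphosphonium bromide
Conditions: PPh3·HBr, MeOH/CH2Cl2, 0 → 23 °C, dark
Reagents that add atoms: triphenylphosphine hydrobromide, [Br-].[PH+](c1ccccc1)(c1ccccc1)c1ccccc1
Why: Phosphonium salt formation from a polyenylic primary alcohol, which ionises far more readily than the isolated allylic hydroxyl of ring B.

Step 21
Reactants: 19 the keto-enal from step 13; 28 the C25 phosphonium bromide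
Product: 29 (3R,3'R,6'R)-19-[(2E)-dec-2-enoyloxy]-3,3'-dihydroxy-7,8-dihydro-β,ε-caroten-8-one (the target)
Conditions: 1,2-epoxybutane (excess), CH2Cl2, 45 °C, argon, dark; then brief reflux in heptane (Z to E equilibration)
Reagents that add atoms: none
Why: Wittig olefination under base-free epoxide conditions that should spare the decenoate ester and the free hydroxyls; the ylide attacks the aldehyde in preference to the C8 ketone and the new C11=C12 bond should equilibrate to E.

**Compound list**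

1 | 2,2-dimethylcyclopentan-1-one | CC1(C)CCCC1=O | starting material
2 | 5,5-dimethylcyclopent-2-en-1-one | CC1(C)CC=CC1=O | intermediate
3 | (S)-2,2-dimethyl-4-(4,4,5,5-tetramethyl-1,3,2-dioxaborolan-2-yl)cyclopentan-1-one | O=C1C[C@@H](B2OC(C)(C)C(C)(C)O2)CC1(C)C | intermediate (not isolated)
4 | (S)-4-hydroxy-2,2-dimethylcyclopentan-1-one | O=C1C[C@@H](O)CC1(C)C | intermediate
5 | (S)-4-[(tert-butyldimethylsilyl)oxy]-2,2-dimethylcyclopentan-1-one | O=C1C[C@@H](O[Si](C)(C)C(C)(C)C)CC1(C)C | intermediate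
6 | 1-[(4S)-4-[(tert-butyldimethylsilyl)oxy]-2,2-dimethyl-1-oxidocyclopentyl]ethane-1-diazonium (zwitterion, scandium-bound; new centres unassigned) | CC([N+]#N)C1([O-])C[C@@H](O[Si](C)(C)C(C)(C)C)CC1(C)C | intermediate (not isolated)
7 | (4R)-4-[(tert-butyldimethylsilyl)oxy]-2,2,6-trimethylcyclohexan-1-one (C6 epimers) | O=C1C(C)C[C@@H](O[Si](C)(C)C(C)(C)C)CC1(C)C | intermediate
8 | (R)-4-[(tert-butyldimethylsilyl)oxy]-2,6,6-trimethylcyclohex-1-en-1-yl trifluoromethanesulfonate | FC(F)(F)S(=O)(=O)OC1=C(C)C[C@@H](O[Si](C)(C)C(C)(C)C)CC1(C)C | intermediate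
9 | ethyl 2-[(R)-4-[(tert-butyldimethylsilyl)oxy]-2,6,6-trimethylcyclohex-1-en-1-yl]acetate | CCOC(=O)CC1=C(C)C[C@@H](O[Si](C)(C)C(C)(C)C)CC1(C)C | intermediate
10 | 2-[(R)-4-[(tert-butyldimethylsilyl)oxy]-2,6,6-trimethylcyclohex-1-en-1-yl]acetic acid | OC(=O)CC1=C(C)C[C@@H](O[Si](C)(C)C(C)(C)C)CC1(C)C | intermediate
11 | but-2-yne-1,4-diol | OCC#CCO | starting material
12 | (E)-2-(tributylstannyl)but-2-ene-1,4-diol | OC/C=C(\CO)[Sn](CCCC)(CCCC)CCCC | intermediate
13 | (E)-4-[(tert-butyldimethylsilyl)oxy]-2-(tributylstannyl)but-2-en-1-ol | CC(C)(C)[Si](C)(C)OC/C=C(\CO)[Sn](CCCC)(CCCC)CCCC | intermediate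
14 | (E)-dec-2-enoic acid | CCCCCCC/C=C/C(=O)O | starting material
15 | (E)-4-[(tert-butyldimethylsilyl)oxy]-2-(tributylstannyl)but-2-en-1-yl (E)-dec-2-enoate | CCCCCCC/C=C/C(=O)OC/C(=C\CO[Si](C)(C)C(C)(C)C)[Sn](CCCC)(CCCC)CCCC | intermediate
16 | 2-[(R)-4-[(tert-butyldimethylsilyl)oxy]-2,6,6-trimethylcyclohex-1-en-1-yl]acetyl chloride | ClC(=O)CC1=C(C)C[C@@H](O[Si](C)(C)C(C)(C)C)CC1(C)C | intermediate (not isolated)
17 | (2E)-4-[(tert-butyldimethylsilyl)oxy]-2-{2-[(4R)-4-[(tert-butyldimethylsilyl)oxy]-2,6,6-trimethylcyclohex-1-en-1-yl]acetyl}but-2-en-1-yl (2E)-dec-2-enoate | CCCCCCC/C=C/C(=O)OC/C(=C\CO[Si](C)(C)C(C)(C)C)C(=O)CC1=C(C)C[C@@H](O[Si](C)(C)C(C)(C)C)CC1(C)C | intermediate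
18 | (2E)-4-hydroxy-2-{2-[(4R)-4-hydroxy-2,6,6-trimethylcyclohex-1-en-1-yl]acetyl}but-2-en-1-yl (2E)-dec-2-enoate | CCCCCCC/C=C/C(=O)OC/C(=C\CO)C(=O)CC1=C(C)C[C@@H](O)CC1(C)C | intermediate
19 | (2E)-2-{2-[(4R)-4-hydroxy-2,6,6-trimethylcyclohex-1-en-1-yl]acetyl}-4-oxobut-2-en-1-yl (2E)-dec-2-enoate | CCCCCCC/C=C/C(=O)OC/C(=C\C=O)C(=O)CC1=C(C)C[C@@H](O)CC1(C)C | intermediate
20 | racemic α-ionone, (E)-4-(2,6,6-trimethylcyclohex-2-en-1-yl)but-3-en-2-one | CC(=O)/C=C/C1C(C)=CCCC1(C)C | starting material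
21 | racemic trans-3-hydroxy-α-ionone, (E)-4-[(1R*,4R*)-4-hydroxy-2,6,6-trimethylcyclohex-2-en-1-yl]but-3-en-2-one (racemate, 1R,4R enantiomer drawn) | CC(=O)/C=C/[C@H]1C(C)=C[C@H](O)CC1(C)C | intermediate
22 | (E)-4-[(1R,4R)-4-hydroxy-2,6,6-trimethylcyclohex-2-en-1-yl]but-3-en-2-one, (3R,6R)-3-hydroxy-α-ionone | CC(=O)/C=C/[C@H]1C(C)=C[C@H](O)CC1(C)C | intermediate
23 | (1E)-1-[(1R,4R)-4-hydroxy-2,6,6-trimethylcyclohex-2-en-1-yl]-3-methylpenta-1,4-dien-3-ol (both carbinol epimers) | C=CC(C)(O)/C=C/[C@H]1C(C)=C[C@H](O)CC1(C)C | intermediate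
24 | [(2E,4E)-5-[(1R,4R)-4-hydroxy-2,6,6-trimethylcyclohex-2-en-1-yl]-3-methylpenta-2,4-dien-1-yl]triphenylphosphonium bromide | C/C(=C\C[P+](c1ccccc1)(c1ccccc1)c1ccccc1)/C=C/[C@H]1C(C)=C[C@H](O)CC1(C)C.[Br-] | intermediate
25 | (2E,4E,6E)-2,7-dimethylocta-2,4,6-trienedial | O=C/C(C)=C/C=C/C=C(C)/C=O | starting material
26 | (2E,4E,6E,8E,10E,12E)-13-[(1R,4R)-4-hydroxy-2,6,6-trimethylcyclohex-2-en-1-yl]-2,7,11-trimethyltrideca-2,4,6,8,10,12-hexaenal | O=C/C(C)=C/C=C/C=C(C)/C=C/C=C(C)/C=C/[C@H]1C(C)=C[C@H](O)CC1(C)C | intermediate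
27 | (2E,4E,6E,8E,10E,12E)-13-[(1R,4R)-4-hydroxy-2,6,6-trimethylcyclohex-2-en-1-yl]-2,7,11-trimethyltrideca-2,4,6,8,10,12-hexaen-1-ol | OC/C(C)=C/C=C/C=C(C)/C=C/C=C(C)/C=C/[C@H]1C(C)=C[C@H](O)CC1(C)C | intermediate
28 | [(2E,4E,6E,8E,10E,12E)-13-[(1R,4R)-4-hydroxy-2,6,6-trimethylcyclohex-2-en-1-yl]-2,7,11-trimethyltrideca-2,4,6,8,10,12-hexaen-1-yl]triphenylphosphonium bromide | [Br-].c1ccccc1[P+](c1ccccc1)(c1ccccc1)C/C(C)=C/C=C/C=C(C)/C=C/C=C(C)/C=C/[C@H]1C(C)=C[C@H](O)CC1(C)C | intermediate
29 | (3R,3'R,6'R)-19-[(2E)-dec-2-enoyloxy]-3,3'-dihydroxy-7,8-dihydro-β,ε-caroten-8-one | CCCCCCC/C=C/C(=O)OC\C(=C/C=C/C(C)=C/C=C/C=C(C)/C=C/C=C(C)/C=C/[C@H]1C(C)=C[C@H](O)CC1(C)C)C(=O)CC1=C(C)C[C@@H](O)CC1(C)C | target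

**Step count and risks**

Total step count: 21.
Longest linear sequence: 11 steps (steps 1–7, 11–13 and 21, from compound 1).

Steps most likely to fail:

Step 4. Addition of the secondary diazoalkane to the carbonyl next to the quaternary carbon may be slow, so that epoxide formation or Lewis-acid-induced β-elimination of the silyloxy group takes over. The fallback sets out from 5 and comes back at 7; it keeps the one-carbon ring expansion but separates insertion and methylation. Ketone 5 would be treated with trimethylsilyldiazomethane and BF3·OEt2 in CH2Cl2 at −78 °C, where the smaller nucleophile should insert between the carbonyl and the CH2 group to give (4S)-4-[(tert-butyldimethylsilyl)oxy]-2,2-dimethyl-6-(trimethylsilyl)cyclohexan-1-one F1. Brief K2CO3 in methanol would remove the C-silyl group to give (4R)-4-[(tert-butyldimethylsilyl)oxy]-2,2-dimethylcyclohexan-1-one F2. This ketone has a single enolisable α-position, so LDA followed by iodomethane should give 7.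

Step 6. Oxidative addition and transmetalation at the tetrasubstituted, doubly flanked alkenyl triflate may be sluggish, with loss of the triflate by hydrolysis or reduction. The fallback sets out from 7 and comes back at 10, replacing the cross-coupling by an ene reaction. Wittig methylenation of 7 (Ph3PCH3Br, KOtBu, toluene, 90 °C) would give tert-butyldimethyl{[(1R)-3,3,5-trimethyl-4-methylidenecyclohexyl]oxy}silane F3. A carbonyl-ene reaction with paraformaldehyde and Me2AlCl (CH2Cl2, −78 → 0 °C) can take the allylic hydrogen only from the methyl-bearing ring carbon and should therefore give 2-[(R)-4-[(tert-butyldimethylsilyl)oxy]-2,6,6-trimethylcyclohex-1-en-1-yl]ethan-1-ol F4 with the alkene at C5=C6. Oxidation with TEMPO and PhI(OAc)2 in MeCN/H2O would then give acid 10.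

Step 11. Transmetalation of the internal, allylically oxygenated stannane may be slow, leaving time for palladium-induced ionisation of the allylic decenoate or protodestannylation. The fallback sets out from 10 and 13 and comes back at 17, forming C8–C9 by addition of an alkenyllithium to an amide and introducing the decenoate afterwards. Acid 10 would be converted (MeNHOMe·HCl, EDC, iPr2NEt) into 2-[(R)-4-[(tert-butyldimethylsilyl)oxy]-2,6,6-trimethylcyclohex-1-en-1-yl]-N-methoxy-N-methylacetamide F5. Alcohol 13 would be silylated (TESCl, imidazole) to (E)-tert-butyldimethyl{[4-(triethylsilyloxy)-3-(tributylstannyl)but-2-en-1-yl]oxy}silane F6. Tin–lithium exchange with n-BuLi at −78 °C would give (Z)-{4-[(tert-butyldimethylsilyl)oxy]-1-(triethylsilyloxy)but-2-en-2-yl}lithium F7, which should add to F5 to give (2E)-4-[(tert-butyldimethylsilyl)oxy]-1-{(4R)-4-[(tert-butyldimethylsilyl)oxy]-2,6,6-trimethylcyclohex-1-en-1-yl}-3-[(triethylsilyloxy)methyl]but-3-en-2-one-type enone, systematically (3E)-5-[(tert-butyldimethylsilyl)oxy]-1-[(4R)-4-[(tert-butyldimethylsilyl)oxy]-2,6,6-trimethylcyclohex-1-en-1-yl]-3-[(triethylsilyloxy)methyl]pent-3-en-2-one F8. Selective removal of the primary triethylsilyl group (PPTS, MeOH/CH2Cl2, 0 °C) would give (3E)-5-[(tert-butyldimethylsilyl)oxy]-1-[(4R)-4-[(tert-butyldimethylsilyl)oxy]-2,6,6-trimethylcyclohex-1-en-1-yl]-3-(hydroxymethyl)pent-3-en-2-one F9, and esterification with 14 (DCC, DMAP) would give 17.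

Further compounds
F1 | step 4 | (4S)-4-[(tert-butyldimethylsilyl)oxy]-2,2-dimethyl-6-(trimethylsilyl)cyclohexan-1-one (C6 epimers) | O=C1C([Si](C)(C)C)C[C@@H](O[Si](C)(C)C(C)(C)C)CC1(C)C
F2 | step 4 | (4R)-4-[(tert-butyldimethylsilyl)oxy]-2,2-dimethylcyclohexan-1-one | O=C1CC[C@@H](O[Si](C)(C)C(C)(C)C)CC1(C)C
F3 | step 6 | tert-butyldimethyl{[(1R)-3,3,5-trimethyl-4-methylidenecyclohexyl]oxy}silane (C5 epimers) | C=C1C(C)C[C@@H](O[Si](C)(C)C(C)(C)C)CC1(C)C
F4 | step 6 | 2-[(R)-4-[(tert-butyldimethylsilyl)oxy]-2,6,6-trimethylcyclohex-1-en-1-yl]ethan-1-ol | OCCC1=C(C)C[C@@H](O[Si](C)(C)C(C)(C)C)CC1(C)C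
F5 | step 11 | 2-[(R)-4-[(tert-butyldimethylsilyl)oxy]-2,6,6-trimethylcyclohex-1-en-1-yl]-N-methoxy-N-methylacetamide | CON(C)C(=O)CC1=C(C)C[C@@H](O[Si](C)(C)C(C)(C)C)CC1(C)C
F6 | step 11 | (E)-tert-butyldimethyl{[4-(triethylsilyloxy)-3-(tributylstannyl)but-2-en-1-yl]oxy}silane | CC[Si](CC)(CC)OC/C(=C\CO[Si](C)(C)C(C)(C)C)[Sn](CCCC)(CCCC)CCCC
F7 | step 11 | (Z)-{4-[(tert-butyldimethylsilyl)oxy]-1-(triethylsilyloxy)but-2-en-2-yl}lithium | CC[Si](CC)(CC)OC/C(=C\CO[Si](C)(C)C(C)(C)C)[Li]
F8 | step 11 | (3E)-5-[(tert-butyldimethylsilyl)oxy]-1-[(4R)-4-[(tert-butyldimethylsilyl)oxy]-2,6,6-trimethylcyclohex-1-en-1-yl]-3-[(triethylsilyloxy)methyl]pent-3-en-2-one | CC[Si](CC)(CC)OC/C(=C\CO[Si](C)(C)C(C)(C)C)C(=O)CC1=C(C)C[C@@H](O[Si](C)(C)C(C)(C)C)CC1(C)C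
F9 | step 11 | (3E)-5-[(tert-butyldimethylsilyl)oxy]-1-[(4R)-4-[(tert-butyldimethylsilyl)oxy]-2,6,6-trimethylcyclohex-1-en-1-yl]-3-(hydroxymethyl)pent-3-en-2-one | OC/C(=C\CO[Si](C)(C)C(C)(C)C)C(=O)CC1=C(C)C[C@@H](O[Si](C)(C)C(C)(C)C)CC1(C)C
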